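**Plan**

1. Numbering (fusicoccane): ring A = cyclopentene C2–C3–C4–C5–C6 (C3 bears C16H2OMe); ring B = eight-membered C1–C2–C6–C7–C8–C9–C10–C11; ring C = cyclopentenone C10–C14; O10 = ether oxygen between C10 and C6.
2. Cuts: C8–OH back to a C8 ketone with an allyl ester helper on C9; then the O10–C6 and C8–C9 bonds together (retro oxa-Michael/Dieckmann); then C9–C10 (acetate aldol), C1–C2 (Nozaki–Hiyama–Kishi) and C6=C7 (Peterson), leaving a ring C aldehyde and a ring A iodide.
3. Forward: ring C from 2-methylcyclopentane-1,3-dione (steps 1–7), ring A from 3-ethoxycyclopent-2-en-1-one (steps 8–10), union at C1–C2 (step 11); the cascade then closes both six-membered oxacycles around O10 and with them ring B (step 14); helper removal and oxidation-state adjustment follow (steps 15–18).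
4. Enabling feature: in the tetrahydropyran O10–C6–C7–C8–C9–C10 the C8 oxygen is 1,3 to the ether carbon C6, so C6/C8 are the β-carbon/acyl carbon of a C6=C7–C8(=O) acrylate and O10–C10–C9 is a β-hydroxy ester; O10 and C1 are cis on ring C, so the alkoxide reaches C6 through the six-membered ring O10–C10–C11–C1–C2–C6.
5. Stereochemistry: C11 by enzymatic desymmetrisation (step 2); C10 by substrate-controlled addition anti to the C1 side chain (step 13); C6 and C7 by the reversible, self-correcting cascade and a kinetic protonation (step 14); C8 by exo hydride delivery (step 18); the C1 and C12 carbinols are temporary.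

Key step: step 14

Remark: between the coupling (step 11) and the oxidation (step 17) the C1 carbinol is carried as both epimers, and between steps 10 and 14 the C6=C7 alkene as an E/Z mixture; both elements are erased later, so the SMILES leave them open.
Assumption: tributyl(methoxymethyl)stannane and methyl 2-(trimethylsilyl)propanoate are taken as purchasable reagents.

**Route**

Step 1
Reactants: 1 2-methylcyclopentane-1,3-dione; 2 allyl bromide
Product: 3 2-allyl-2-methylcyclopentane-1,3-dione
Conditions: 1 M aq NaOH, allyl bromide, rt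
Reagents that add atoms: allyl bromide C=CCBr
Why: C-Alkylation (SN2) of the stabilised dione enolate with the allylic halide attaches the three-carbon group whose first carbon becomes C1 to the future C11, which is not yet a stereocentre because the two carbonyl groups are still equivalent.

Step 2
Reactants: 3 2-allyl-2-methylcyclopentane-1,3-dione
Product: 4 (2S,3S)-2-allyl-3-hydroxy-2-methylcyclopentan-1-one
Conditions: baker's yeast (Saccharomyces cerevisiae), sucrose, H2O, 30 °C
Reagents that add atoms: none
Why: Enzymatic desymmetrising reduction of a 2,2-disubstituted cyclopentane-1,3-dione (yeast ketoreductase, reagent control) should reduce one of the two enantiotopic carbonyl groups from one face, which makes the quaternary carbon (future C11) S and puts the new hydroxyl (future C12 oxygen) cis to the allyl group.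

Step 3
Reactants: 4 (2S,3S)-2-allyl-3-hydroxy-2-methylcyclopentan-1-one
Product: 5 (2S,3S)-2-allyl-3-[(tert-butyldimethylsilyl)oxy]-2-methylcyclopentan-1-one
Conditions: TBSCl, imidazole, DMF, rt
Reagents that add atoms: tert-butyldimethylsilyl chloride CC(C)(C)[Si](C)(C)Cl
Why: Silyl ether formation at the secondary hydroxyl masks the C12 oxygen through the base- and organometal-mediated steps until step 16.

Step 4
Reactants: 5 (2S,3S)-2-allyl-3-[(tert-butyldimethylsilyl)oxy]-2-methylcyclopentan-1-one
Product: 6 (2S,3S)-3-[(tert-butyldimethylsilyl)oxy]-2-methyl-2-[(E)-prop-1-enyl]cyclopentan-1-one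
Conditions: RuHCl(CO)(PPh3)3 (cat.), toluene, 80 °C
Reagents that add atoms: none
Why: Ruthenium hydride-catalysed alkene isomerisation (hydrometalation/β-hydride elimination) moves the terminal double bond into the internal position next to the quaternary carbon, where it must stop, so that ozonolysis later leaves exactly one carbon (C1) on C11.

Step 5
Reactants: 6 (2S,3S)-3-[(tert-butyldimethylsilyl)oxy]-2-methyl-2-[(E)-prop-1-enyl]cyclopentan-1-one; 7 acetone
Product: 8 (2S,3S)-3-[(tert-butyldimethylsilyl)oxy]-5-(2-hydroxypropan-2-yl)-2-methyl-2-[(E)-prop-1-enyl]cyclopentan-1-one (both C5 epimers)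
Conditions: LDA, THF, −78 °C; then acetone, −78 °C; aq NH4Cl at −78 °C
Reagents that add atoms: acetone CC(C)=O
Why: Deprotonation can occur only at the one enolisable α-methylene (future C14), and the aldol addition of this lithium enolate to acetone brings in the three carbons of the isopropyl group, the new C14 stereocentre being removed again in step 6.

Step 6
Reactants: 8 (2S,3S)-3-[(tert-butyldimethylsilyl)oxy]-5-(2-hydroxypropan-2-yl)-2-methyl-2-[(E)-prop-1-enyl]cyclopentan-1-one
Product: 10 (2S,3S)-3-[(tert-butyldimethylsilyl)oxy]-2-methyl-5-(propan-2-ylidene)-2-[(E)-prop-1-enyl]cyclopentan-1-one, via mesylate 9 (not isolated)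
Conditions: MsCl, Et3N, CH2Cl2, 0 °C to rt
Reagents that add atoms: none
Why: Mesylation of the tertiary aldol hydroxyl and amine-induced E1cB elimination through the ketone enolate should give the conjugated exocyclic enone, whose alkene is electron-poor and therefore protected against ozone in step 7.

Step 7
Reactants: 10 (2S,3S)-3-[(tert-butyldimethylsilyl)oxy]-2-methyl-5-(propan-2-ylidene)-2-[(E)-prop-1-enyl]cyclopentan-1-one
Product: 12 (1R,5S)-5-[(tert-butyldimethylsilyl)oxy]-1-methyl-2-oxo-3-(propan-2-ylidene)cyclopentane-1-carbaldehyde, via ozonide 11 (not isolated)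
Conditions: O3, CH2Cl2, −78 °C (stopped when 10 is consumed); then Me2S, −78 °C to rt
Reagents that add atoms: ozone [O-][O+]=O
Why: Ozonolysis with reductive work-up should cleave the electron-richer disubstituted propenyl alkene much faster than the carbonyl-conjugated tetrasubstituted one and so unveils the C1 aldehyde on the quaternary C11 without touching a stereocentre.

Step 8
Reactants: 13 3-ethoxycyclopent-2-en-1-one; 14 tributyl(methoxymethyl)stannane
Product: 16 3-(methoxymethyl)cyclopent-2-en-1-one, via tertiary allylic alcohol 15 (not isolated)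
Conditions: 14, n-BuLi, THF, −78 °C; then 13, −78 to 0 °C; then 1 M aq HCl, rt
Reagents that add atoms: tributyl(methoxymethyl)stannane CCCC[Sn](CCCC)(CCCC)COC; water O
Why: Stork–Danheiser transposition: (methoxymethyl)lithium from tin–lithium exchange adds 1,2 to the vinylogous ester and acid hydrolysis of the resulting enol ether with loss of ethanol gives the enone that carries C16 on the future C3.

Step 9
Reactants: 16 3-(methoxymethyl)cyclopent-2-en-1-one
Product: 17 2-iodo-3-(methoxymethyl)cyclopent-2-en-1-one
Conditions: I2, pyridine, CH2Cl2, rt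
Reagents that add atoms: iodine II
Why: α-Iodination of the enone by the amine-mediated addition–iodination–elimination sequence (Baylis–Hillman-type mechanism) puts the halogen on the future C2, between the C3 substituent and the C6 carbonyl.

Step 10
Reactants: 17 2-iodo-3-(methoxymethyl)cyclopent-2-en-1-one; 18 methyl 2-(trimethylsilyl)propanoate
Product: 20 methyl 2-[2-iodo-3-(methoxymethyl)cyclopent-2-en-1-ylidene]propanoate (E/Z mixture), via β-silyl alkoxide adduct 19 (not isolated)
Conditions: 18, LDA, THF, −78 °C; then 17, −78 °C to rt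
Reagents that add atoms: methyl 2-(trimethylsilyl)propanoate CC(C(=O)OC)[Si](C)(C)C
Why: Peterson olefination: the lithium enolate of the α-silyl ester adds to the C6 carbonyl and the β-silyl alkoxide loses lithium trimethylsilanolate spontaneously to give the tetrasubstituted C6=C7 alkene, whose geometry need not be controlled because it is erased in step 14.

Step 11
Reactants: 12 (1R,5S)-5-[(tert-butyldimethylsilyl)oxy]-1-methyl-2-oxo-3-(propan-2-ylidene)cyclopentane-1-carbaldehyde; 20 methyl 2-[2-iodo-3-(methoxymethyl)cyclopent-2-en-1-ylidene]propanoate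
Product: 22 C1 carbinol joining ring A and ring C (ring A of 20 bonded at C2 to C1H(OH), which is bonded to the quaternary C11 of the ring C unit of 12; both C1 epimers), via alkenylchromium dichloride 21 (not isolated)
Conditions: CrCl2 (4 equiv), NiCl2 (cat.), DMSO, rt
Reagents that add atoms: none
Why: Nozaki–Hiyama–Kishi reaction: the alkenylchromium species formed from the iodide under nickel catalysis adds chemoselectively to the aldehyde in the presence of the ketone and the ester and forms the C1–C2 bond between the two rings, the configuration of the new C1 carbinol being irrelevant because C1 becomes a ketone in step 17.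

Step 12
Reactants: 22 C1 carbinol joining ring A and ring C
Product: 23 C1 tert-butyldimethylsilyl ether of 22
Conditions: TBSOTf, 2,6-lutidine, CH2Cl2, −78 to 0 °C
Reagents that add atoms: tert-butyldimethylsilyl triflate CC(C)(C)[Si](C)(C)OS(=O)(=O)C(F)(F)F
Why: Silyl triflate and a hindered pyridine base silylate the congested secondary allylic alcohol, so that in steps 13 and 14 C1 offers neither a free hydroxyl nor a carbonyl group that would open a retro-aldol path for the C10 alkoxide.

Step 13
Reactants: 23 C1 tert-butyldimethylsilyl ether of 22; 24 allyl acetate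
Product: 25 tertiary C10 carbinol bearing CH2CO2allyl (C9) on C10, hydroxyl cis to C1 and to the C12 silyl ether, C9 cis to the C11 methyl
Conditions: allyl acetate, LDA, THF, −78 °C; CeCl3; then 23, −78 °C; AcOH at −78 °C
Reagents that add atoms: allyl acetate CC(=O)OCC=C
Why: Aldol-type 1,2-addition of the cerium-modified lithium enolate of allyl acetate to the non-enolisable C10 ketone should take place on the face of ring C that carries only the C11 methyl group, opposite to the C1 side chain and the cis C12 silyl ether, which sets C10 with its hydroxyl cis to C1 as the target requires.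

Step 14
Reactants: 25 tertiary C10 carbinol bearing CH2CO2allyl on C10
Product: 27 tetracyclic β-keto ester (target skeleton with O10–C6 bridge, C8 ketone, allyl ester on C9, equatorial C7 methyl, C1 and C12 silyl ethers, C14 isopropylidene), via oxa-Michael adduct 26 (not isolated)
Conditions: NaH (2.5 equiv), THF, 0 °C to rt; then LDA (2 equiv), −78 °C; then AcOH, −78 °C
Reagents that add atoms: none
Why: The sodium alkoxide of O10 adds to C6 of the C6=C7–C8 unsaturated ester (oxa-Michael addition, 6-exo-trig, closing the ring O10–C10–C11–C1–C2–C6), and after proton transfer the C9 ester enolate attacks the C8 methyl ester (Dieckmann condensation, 6-exo-trig, closing the tetrahydropyranone O10–C6–C7–C8–C9–C10 and with it the eight-membered ring B), the sequence ending as the sodium enolate of the β-keto ester. The closest known reaction types are the tandem oxa-Michael/Dieckmann annulation of β-hydroxy esters with acrylates to 3-alkoxycarbonyl-tetrahydropyran-4-ones and the Dieckmann closure of cis-2,6-disubstituted tetrahydropyran diesters to 9-oxabicyclo[3.3.1]nonan-3-ones. C6 is controlled by C10 and C11: the conjugate addition is reversible and only the C6 epimer whose C7 arm is 1,3-diaxial to the C9 arm on the new oxacycle can close, so both alkene isomers of 25 and both faces of C6 funnel into one configuration. C7 is fixed at the end, when the α,γ-dianion made with LDA is protonated at C7 from the exo face, anti to the axial C6–C2 bond, which places the methyl group equatorial whatever the C7 configuration of 26 was; C9 stays a mixture or enol because its ester is removed in step 15. The step needs O-attack at C6 before any C9 enolate chemistry and Dieckmann closure from C9 rather than from C7: the alkoxide forms first and a second negative charge next to it is disfavoured until it has added, and only closure from C9 gives a β-keto ester with an acidic hydrogen between the carbonyls, which drains all the equilibria.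

Step 15
Reactants: 27 tetracyclic β-keto ester
Product: 29 tetracyclic C8 ketone (C9 now CH2; C1 and C12 silyl ethers, C14 isopropylidene), via β-keto acid 28 (not isolated)
Conditions: Pd(PPh3)4 (cat.), morpholine, THF, rt
Reagents that add atoms: none
Why: Palladium-catalysed deallylation of the allyl β-keto ester (π-allylpalladium formation and allyl transfer to morpholine) followed by spontaneous decarboxylation removes the C9 helper under neutral conditions that leave the silyl ethers, the β-alkoxy ketone and the alkenes untouched.

Step 16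
Reactants: 29 tetracyclic C8 ketone
Product: 30 C1,C12-diol C8-ketone
Conditions: HF·pyridine, pyridine, THF, 0 °C to rt
Reagents that add atoms: none
Why: Fluoride cleaves both silyl ethers under buffered, non-basic conditions, which frees the C1 and C12 hydroxyls without the risk of opening the β-alkoxy ketone by retro-oxa-Michael reaction.

Step 17
Reactants: 30 C1,C12-diol C8-ketone
Product: 32 C1,C8,C12-trione with the C13=C14 enone and the C14 isopropyl group (8-oxo analogue of the target), via deconjugated trione 31 (not isolated)
Conditions: Dess–Martin periodinane, NaHCO3, CH2Cl2, rt; then Et3N, rt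
Reagents that add atoms: none
Why: Dess–Martin oxidation turns both secondary alcohols into ketones, and the amine then moves the exocyclic alkene of the β,γ-unsaturated C12 ketone into conjugation through the dienolate formed at the doubly activated C13 (base-mediated alkene isomerisation), which creates the C13=C14 enone and the isopropyl group while the much less acidic C7 hydrogen is left alone.

Step 18
Reactants: 32 C1,C8,C12-trione
Product: 33 alterbrassicicene C
Conditions: NaBH4, MeOH/CH2Cl2 (1:1), −78 °C
Reagents that add atoms: none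
Why: Chemoselective borohydride reduction: the saturated, accessible C8 ketone should react much faster than the two hindered conjugated ketones at low temperature without a cerium salt, and hydride delivery to the exo face of the 9-oxabicyclo[3.3.1]nonanone, away from the C1 bridge, gives the endo (axial) C8 alcohol of the target.

**Compound list**

1 | 2-methylcyclopentane-1,3-dione | CC1C(=O)CCC1=O | starting material
2 | allyl bromide | C=CCBr | starting material
3 | 2-allyl-2-methylcyclopentane-1,3-dione | C=CCC1(C)C(=O)CCC1=O | intermediate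
4 | (2S,3S)-2-allyl-3-hydroxy-2-methylcyclopentan-1-one (OH cis to allyl) | C=CC[C@]1(C)C(=O)CC[C@@H]1O | intermediate
5 | (2S,3S)-2-allyl-3-[(tert-butyldimethylsilyl)oxy]-2-methylcyclopentan-1-one | C=CC[C@]1(C)C(=O)CC[C@@H]1O[Si](C)(C)C(C)(C)C | intermediate
6 | (2S,3S)-3-[(tert-butyldimethylsilyl)oxy]-2-methyl-2-[(E)-prop-1-enyl]cyclopentan-1-one | C/C=C/[C@]1(C)C(=O)CC[C@@H]1O[Si](C)(C)C(C)(C)C | intermediate
7 | acetone | CC(C)=O | starting material
8 | (2S,3S)-3-[(tert-butyldimethylsilyl)oxy]-5-(2-hydroxypropan-2-yl)-2-methyl-2-[(E)-prop-1-enyl]cyclopentan-1-one (both C5 epimers) | C/C=C/[C@]1(C)C(=O)C(C(C)(C)O)C[C@@H]1O[Si](C)(C)C(C)(C)C | intermediate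
9 | tertiary methanesulfonate of 8 | C/C=C/[C@]1(C)C(=O)C(C(C)(C)OS(C)(=O)=O)C[C@@H]1O[Si](C)(C)C(C)(C)C | intermediate (not isolated)
10 | (2S,3S)-3-[(tert-butyldimethylsilyl)oxy]-2-methyl-5-(propan-2-ylidene)-2-[(E)-prop-1-enyl]cyclopentan-1-one | C/C=C/[C@]1(C)C(=O)C(=C(C)C)C[C@@H]1O[Si](C)(C)C(C)(C)C | intermediate
11 | secondary ozonide (3-methyl-1,2,4-trioxolan-5-yl in place of the propenyl group of 10) | CC1OOC(O1)[C@]2(C)C(=O)C(=C(C)C)C[C@@H]2O[Si](C)(C)C(C)(C)C | intermediate (not isolated)
12 | (1R,5S)-5-[(tert-butyldimethylsilyl)oxy]-1-methyl-2-oxo-3-(propan-2-ylidene)cyclopentane-1-carbaldehyde (ring C aldehyde; CHO = C1, quaternary carbon = C11) | O=C[C@]1(C)C(=O)C(=C(C)C)C[C@@H]1O[Si](C)(C)C(C)(C)C | intermediate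
13 | 3-ethoxycyclopent-2-en-1-one | CCOC1=CC(=O)CC1 | starting material
14 | tributyl(methoxymethyl)stannane | CCCC[Sn](CCCC)(CCCC)COC | starting material
15 | 3-ethoxy-1-(methoxymethyl)cyclopent-2-en-1-ol (formed as its lithium alkoxide, racemic) | CCOC1=CC(O)(COC)CC1 | intermediate (not isolated)
16 | 3-(methoxymethyl)cyclopent-2-en-1-one | COCC1=CC(=O)CC1 | intermediate
17 | 2-iodo-3-(methoxymethyl)cyclopent-2-en-1-one | COCC1=C(I)C(=O)CC1 | intermediate
18 | methyl 2-(trimethylsilyl)propanoate | CC(C(=O)OC)[Si](C)(C)C | starting material
19 | methyl 2-[1-hydroxy-2-iodo-3-(methoxymethyl)cyclopent-2-en-1-yl]-2-(trimethylsilyl)propanoate (formed as its lithium alkoxide) | COCC1=C(I)C(O)(C(C)(C(=O)OC)[Si](C)(C)C)CC1 | intermediate (not isolated)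
20 | methyl 2-[2-iodo-3-(methoxymethyl)cyclopent-2-en-1-ylidene]propanoate (ring A iodide, E/Z mixture) | COCC1=C(I)C(=C(C)C(=O)OC)CC1 | intermediate
21 | alkenylchromium dichloride from 20 (CrCl2 in place of iodine) | COCC1=C([Cr](Cl)Cl)C(=C(C)C(=O)OC)CC1 | intermediate (not isolated)
22 | C1 carbinol: ring A dienoate of 20 bonded at C2 to C1H(OH), which is bonded to C11 of ring C (C11 methyl, C10 ketone, C14 isopropylidene, C12 OTBS cis to C1, as in 12); both C1 epimers | COCC1=C(C(O)[C@@]2(C)[C@@H](O[Si](C)(C)C(C)(C)C)CC(=C(C)C)C2=O)C(=C(C)C(=O)OC)CC1 | intermediate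
23 | C1 tert-butyldimethylsilyl ether of 22 | COCC1=C(C(O[Si](C)(C)C(C)(C)C)[C@@]2(C)[C@@H](O[Si](C)(C)C(C)(C)C)CC(=C(C)C)C2=O)C(=C(C)C(=O)OC)CC1 | intermediate
24 | allyl acetate | CC(=O)OCC=C | starting material
25 | 23 with C10 as tertiary carbinol bearing CH2CO2allyl (C9); C10 OH cis to C1 and to the C12 silyl ether, C9 cis to the C11 methyl | COCC1=C(C(O[Si](C)(C)C(C)(C)C)[C@@]2(C)[C@@H](O[Si](C)(C)C(C)(C)C)CC(=C(C)C)[C@]2(O)CC(=O)OCC=C)C(=C(C)C(=O)OC)CC1 | intermediate
26 | oxa-Michael adduct: O10 bonded to C6 (ring O10–C10–C11–C1–C2–C6 cis-fused to ring C); C6 carries C7H(CH3)CO2Me syn to the C10 arm CH2CO2allyl | COCC1=C2C(O[Si](C)(C)C(C)(C)C)[C@@]3(C)[C@@H](O[Si](C)(C)C(C)(C)C)CC(=C(C)C)[C@@]3(CC(=O)OCC=C)O[C@]2(CC1)C(C)C(=O)OC | intermediate (not isolated)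
27 | tetracyclic β-keto ester: C6, C7, C10, C11 as in the target; C8 ketone, allyl ester on C9 (epimers/enol), C1 and C12 OTBS, C14 isopropylidene | COCC1=C2C(O[Si](C)(C)C(C)(C)C)[C@@]3(C)[C@@H](O[Si](C)(C)C(C)(C)C)CC(=C(C)C)[C@]34C(C(=O)OCC=C)C(=O)[C@H](C)[C@@]2(CC1)O4 | intermediate
28 | β-keto acid from 27 (CO2H on C9) | COCC1=C2C(O[Si](C)(C)C(C)(C)C)[C@@]3(C)[C@@H](O[Si](C)(C)C(C)(C)C)CC(=C(C)C)[C@]34C(C(=O)O)C(=O)[C@H](C)[C@@]2(CC1)O4 | intermediate (not isolated)
29 | tetracyclic C8 ketone, C9 = CH2, C1 and C12 OTBS, C14 isopropylidene | COCC1=C2C(O[Si](C)(C)C(C)(C)C)[C@@]3(C)[C@@H](O[Si](C)(C)C(C)(C)C)CC(=C(C)C)[C@]34CC(=O)[C@H](C)[C@@]2(CC1)O4 | intermediate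
30 | C1,C12-diol C8-ketone | COCC1=C2C(O)[C@@]3(C)[C@@H](O)CC(=C(C)C)[C@]34CC(=O)[C@H](C)[C@@]2(CC1)O4 | intermediate
31 | C1,C8,C12-trione with C14 isopropylidene (C13 = CH2) | COCC1=C2C(=O)[C@@]3(C)C(=O)CC(=C(C)C)[C@]34CC(=O)[C@H](C)[C@@]2(CC1)O4 | intermediate (not isolated)
32 | C1,C8,C12-trione with C13=C14 and C14 isopropyl (8-oxo analogue of the target) | COCC1=C2C(=O)[C@@]3(C)C(=O)C=C(C(C)C)[C@]34CC(=O)[C@H](C)[C@@]2(CC1)O4 | intermediate
33 | alterbrassicicene C | COCC1=C2C(=O)[C@@]3(C)C(=O)C=C(C(C)C)[C@]34C[C@H](O)[C@H](C)[C@@]2(CC1)O4 | target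

**Totals and risks**

Total step count: 18. Longest linear sequence: 15 steps (steps 1–7 and 11–18, from 2-methylcyclopentane-1,3-dione).

The three steps most likely to fail:

Step 14. What may go wrong: the tertiary sodium alkoxide may expel its two-carbon arm by retro-aldol cleavage, or may not add to the fully substituted C6, faster than the cascade runs forward. The fallback sets out from 17 and 12 and comes back at 26; it makes the C6–O10 bond by ketalisation and the C9–C10 bond by oxocarbenium alkylation, so that no aldolate is exposed to base. Iodoenone 17 is treated with the lithium enolate of methyl propanoate (LDA, THF, −78 °C) to give the tertiary alcohol methyl 2-[1-hydroxy-2-iodo-3-(methoxymethyl)cyclopent-2-en-1-yl]propanoate F1. Nozaki–Hiyama–Kishi coupling of F1 with 12 (CrCl2, cat. NiCl2, DMSO) should give the C1,C6-diol C10-ketone F2, whose tertiary C6 hydroxyl should close onto the C10 ketone to a six-membered hemiketal. Silylation of the secondary C1 hydroxyl (TBSOTf, 2,6-lutidine, −78 °C) should give the C1 silyl ether hemiketal F3. F3 is then treated with the silyl ketene acetal 1-(allyloxy)-1-(trimethylsilyloxy)ethene F4 (made from 24 with LDA and TMSCl at −78 °C and used cold) and catalytic TMSOTf in CH2Cl2 at −78 °C. Mukaiyama-type addition to the C10 oxocarbenium ion from the face of the C11 methyl group should give 26; the C6 epimers may interconvert through reversible ionisation of the tertiary allylic C6–O bond under the Lewis acid. 26 is then closed to 27 by the Dieckmann half of step 14 alone (NaH, THF; then LDA and cold AcOH).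

Step 11. What may go wrong: oxidative addition and carbonyl addition between two congested partners may be slower than reduction of the iodide or deformylation of 12, and the new C1 chromium alkoxide may lactonise onto the C8 ester of the Z-dienoate. The fallback sets out from 17 and 12 and comes back at 23; it reverses the order of union and olefination. The less hindered and more easily activated α-iodoenone 17 is coupled with 12 under the same Nozaki–Hiyama–Kishi conditions to give the C1 carbinol with a C6 enone F5. Silylation (TBSOTf, 2,6-lutidine) gives the C1 silyl ether F6. Peterson olefination of F6 with the lithium enolate of 18 at the C6 ketone, which is less shielded than the neopentylic C10 ketone next to the tetrasubstituted alkene, should then give 23.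

Step 18. What may go wrong: hydride may also attack the C12 enone (at the carbonyl or in the conjugate sense) or approach C8 from the endo face, so that chemo- or stereoselectivity is lost. The fallback sets out from 29 and comes back at 33; the C8 ketone is reduced while it is the only carbonyl group, and the new hydroxyl is carried through the oxidation under protection. Reduction of 29 (NaBH4, MeOH, 0 °C, exo attack) should give the endo C8 alcohol F7. Acylation with allyl chloroformate (pyridine, DMAP) gives the C8 allyl carbonate F8. HF·pyridine removes both silyl ethers to give the C1,C12-diol C8 allyl carbonate F9. Dess–Martin oxidation followed by Et3N gives the C1,C12-dione with the C13=C14 enone and C8 allyl carbonate F10. Pd(PPh3)4 and morpholine then remove the allyl carbonate to give 33.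

**Further compounds**

F1 | step 14 | methyl 2-[1-hydroxy-2-iodo-3-(methoxymethyl)cyclopent-2-en-1-yl]propanoate | COCC1=C(I)C(O)(C(C)C(=O)OC)CC1
F2 | step 14 | C1,C6-diol C10-ketone from F1 and 12 (open form of the hemiketal) | COCC1=C(C(O)[C@@]2(C)[C@@H](O[Si](C)(C)C(C)(C)C)CC(=C(C)C)C2=O)C(O)(C(C)C(=O)OC)CC1
F3 | step 14 | C1 silyl ether hemiketal (O bridging C6 and C10, OH on C10) | COCC1=C2C(O[Si](C)(C)C(C)(C)C)[C@@]3(C)[C@@H](O[Si](C)(C)C(C)(C)C)CC(=C(C)C)C3(O)OC2(CC1)C(C)C(=O)OC
F4 | step 14 | 1-(allyloxy)-1-(trimethylsilyloxy)ethene | C=C(OCC=C)O[Si](C)(C)C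
F5 | step 11 | C1 carbinol with C6 enone (from 17 and 12) | COCC1=C(C(O)[C@@]2(C)[C@@H](O[Si](C)(C)C(C)(C)C)CC(=C(C)C)C2=O)C(=O)CC1
F6 | step 11 | C1 tert-butyldimethylsilyl ether of F5 | COCC1=C(C(O[Si](C)(C)C(C)(C)C)[C@@]2(C)[C@@H](O[Si](C)(C)C(C)(C)C)CC(=C(C)C)C2=O)C(=O)CC1
F7 | step 18 | endo C8 alcohol of 29 | COCC1=C2C(O[Si](C)(C)C(C)(C)C)[C@@]3(C)[C@@H](O[Si](C)(C)C(C)(C)C)CC(=C(C)C)[C@]34C[C@H](O)[C@H](C)[C@@]2(CC1)O4
F8 | step 18 | C8 allyl carbonate of F7 | COCC1=C2C(O[Si](C)(C)C(C)(C)C)[C@@]3(C)[C@@H](O[Si](C)(C)C(C)(C)C)CC(=C(C)C)[C@]34C[C@H](OC(=O)OCC=C)[C@H](C)[C@@]2(CC1)O4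
F9 | step 18 | C1,C12-diol C8 allyl carbonate | COCC1=C2C(O)[C@@]3(C)[C@@H](O)CC(=C(C)C)[C@]34C[C@H](OC(=O)OCC=C)[C@H](C)[C@@]2(CC1)O4
F10 | step 18 | C8 allyl carbonate of alterbrassicicene C | COCC1=C2C(=O)[C@@]3(C)C(=O)C=C(C(C)C)[C@]34C[C@H](OC(=O)OCC=C)[C@H](C)[C@@]2(CC1)O4
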